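**Plan**

1. Germacrane numbering is used: ring C1–C10, lactone carbons C11–C13, C14 on C10, C15 on C4. The enabling feature is that the lactone oxygen on C6 and the acetoxy oxygen on C15 sit at the two ends of the C4=C5 allyl unit (O–C6–C5=C4–C15–O). This is the 1,4-adduct of a C6=C5–C4=C15 diene, so O–C6 and C15–OAc are cut together: a palladium-catalysed 1,4-acyloxylation in which a carboxyl group on C11 closes the γ-lactone.
2. Earlier cuts: C11=C13 (decarboxylative Mannich methylenation; the second carboxyl of a malonate is the helper and is removed there), C5=C6 (dehydration), C4–C5 (Nozaki–Hiyama–Kishi closure of the ten-membered ring), C7–C11 (malonate Michael addition), C6=C7 (cross-metathesis), C10=C1 (aldol condensation on a γ-butyrolactone that holds C14 and O8).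
3. Forward order: the temporary butyrolactone ring fixes the C1=C10 geometry and is reduced open; the chain is extended to an enal and malonate is added; the ten-membered carbocycle is closed; the diene diacid is lactonised (key); methylenation and desilylation finish.
4. Stereochemistry: C8 is bought; C7 is set by an (S)-diarylprolinol silyl ether catalyst; C6 is relayed from C7 in the key step, which also sets the C4=C5 geometry through the ring.

Key step: step 12

Remark: (R)-5-(hydroxymethyl)dihydrofuran-2(3H)-one (from D-glutamic acid) is taken as commercial.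
Remark: the (S)-catalyst in step 8 is assigned from the usual shielding model for diarylprolinol silyl ethers (attack anti to the carbinol arm on the s-trans (E)-iminium). This model gives the (3R) centre of 16 when the β-substituent ranks highest, as with β-aryl enals; both enantiomers of the catalyst are available.

**Step 1**
Reactants: 1 pent-4-yn-1-ol
Product: 2 4-iodopent-4-en-1-ol
Conditions: NaI, Me3SiCl, H2O, MeCN, rt
Reagents that add atoms: sodium iodide, [Na+].[I-]
Why: Markovnikov hydroiodination of the terminal alkyne by HI made in situ should give the 2-iodoalkene and leave the alcohol untouched.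

**Step 2**
Reactants: 2 4-iodopent-4-en-1-ol
Product: 3 4-iodopent-4-enal
Conditions: Dess–Martin periodinane, CH2Cl2, 0 °C to rt
Reagents that add atoms: none
Why: Dess–Martin oxidation of a primary alcohol stops at the aldehyde and tolerates the vinyl iodide.

**Step 3**
Reactants: 4 (R)-5-(hydroxymethyl)dihydrofuran-2(3H)-one
Product: 6 (R)-5-vinyldihydrofuran-2(3H)-one, via lactone aldehyde 5 (not isolated)
Conditions: Dess–Martin periodinane, CH2Cl2, 0 °C; crude 5 added to Ph3P=CH2 (from Ph3PCH3Br, KOtBu), THF, −78 to 0 °C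
Reagents that add atoms: methyltriphenylphosphonium bromide, C[P+](c1ccccc1)(c1ccccc1)c1ccccc1.[Br-]
Why: Dess–Martin oxidation followed by Wittig methylenation of the crude aldehyde at low temperature should keep the bought C8 stereocentre intact.

**Step 4**
Reactants: 6 (R)-5-vinyldihydrofuran-2(3H)-one; 3 4-iodopent-4-enal
Product: 9 (R,E)-3-(4-iodopent-4-en-1-ylidene)-5-vinyldihydrofuran-2(3H)-one, via lithium aldolate 7 (not isolated), via aldol mesylate 8 (not isolated)
Conditions: LiN(iPr)2, THF, −78 °C; 3; MsCl, −78 to 0 °C; DBU, rt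
Reagents that add atoms: none
Why: aldol condensation (enolate addition, mesylation, E1cB elimination) should give the thermodynamically favoured (E)-alkylidene lactone, whose ring fixes the future C1=C10 geometry (C2 cis to C9); the two transient stereocentres are destroyed.

**Step 5**
Reactants: 9 (R,E)-3-(4-iodopent-4-en-1-ylidene)-5-vinyldihydrofuran-2(3H)-one
Product: 10 (R,E)-2-(2-hydroxybut-3-en-1-yl)-6-iodohepta-2,6-dien-1-ol
Conditions: iBu2AlH, CH2Cl2, −78 to 0 °C; aqueous potassium sodium tartrate
Reagents that add atoms: none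
Why: 1,2-hydride reduction of the α-alkylidene lactone opens the temporary ring to the allylic 1,4-diol, freeing C14–OH and C8–OH with the olefin geometry unchanged.

**Step 6**
Reactants: 10 (R,E)-2-(2-hydroxybut-3-en-1-yl)-6-iodohepta-2,6-dien-1-ol
Product: 12 (R,E)-2-[2-(tert-butyldimethylsilyloxy)but-3-en-1-yl]-6-iodohepta-2,6-dien-1-yl isobutyrate, via primary isobutyrate 11 (not isolated)
Conditions: iPrCOCl, 2,4,6-collidine, CH2Cl2, −78 °C; then TBSOTf, −78 to 0 °C
Reagents that add atoms: isobutyryl chloride, CC(C)C(Cl)=O; tert-butyldimethylsilyl trifluoromethanesulfonate, CC(C)(C)[Si](C)(C)OS(=O)(=O)C(F)(F)F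
Why: kinetic acylation should select the primary allylic alcohol over the secondary one, and silylation then protects C8–OH in the same flask.

**Step 7**
Reactants: 12 (R,E)-2-[2-(tert-butyldimethylsilyloxy)but-3-en-1-yl]-6-iodohepta-2,6-dien-1-yl isobutyrate; 13 (E)-but-2-enal
Product: 14 (2E,4R,6E)-4-(tert-butyldimethylsilyloxy)-10-iodo-6-(isobutyryloxymethyl)undeca-2,6,10-trienal
Conditions: second-generation Hoveyda–Grubbs catalyst (5 mol%), CH2Cl2, 40 °C
Reagents that add atoms: none
Why: olefin cross-metathesis of the only monosubstituted alkene with crotonaldehyde should give the (E)-enal; the trisubstituted olefin and the 2-iodoalkene are too hindered to react.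

**Step 8**
Reactants: 14 (2E,4R,6E)-4-(tert-butyldimethylsilyloxy)-10-iodo-6-(isobutyryloxymethyl)undeca-2,6,10-trienal; 15 diallyl malonate
Product: 16 diallyl 2-[(3R,4R,6E)-4-(tert-butyldimethylsilyloxy)-10-iodo-6-(isobutyryloxymethyl)-1-oxoundeca-6,10-dien-3-yl]malonate
Conditions: (S)-2-[bis(3,5-bis(trifluoromethyl)phenyl)(trimethylsilyloxy)methyl]pyrrolidine (10 mol%), EtOH, 0 °C to rt
Reagents that add atoms: none
Why: iminium-catalysed asymmetric Michael addition; the catalyst shields one face of the (E)-iminium so that malonate should add to C7 with the target configuration (catalyst control, expected to override the neighbouring C8 centre).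

**Step 9**
Reactants: 16 diallyl 2-[(3R,4R,6E)-4-(tert-butyldimethylsilyloxy)-10-iodo-6-(isobutyryloxymethyl)-1-oxoundeca-6,10-dien-3-yl]malonate
Product: 17 diallyl 8-(tert-butyldimethylsilyloxy)-5-hydroxy-14-(isobutyryloxy)germacra-1(10),4(15)-diene-12,13-dioate
Conditions: CrCl2 (10 equiv), NiCl2 (2 mol%), DMSO–THF, 0.003 M, rt
Reagents that add atoms: none
Why: Nozaki–Hiyama–Kishi reaction: the alkenylchromium formed from the 2-iodoalkene should add chemoselectively to the aldehyde at high dilution and close the ten-membered ring at C4–C5; the C5 carbinol forms as a mixture and is removed in step 10.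

**Step 10**
Reactants: 17 diallyl 8-(tert-butyldimethylsilyloxy)-5-hydroxy-14-(isobutyryloxy)germacra-1(10),4(15)-diene-12,13-dioate
Product: 18 diallyl 8-(tert-butyldimethylsilyloxy)-14-(isobutyryloxy)germacra-1(10),4(15),5-triene-12,13-dioate
Conditions: Burgess reagent, toluene, 60 °C
Reagents that add atoms: none
Why: Burgess syn-dehydration can only remove a hydrogen from C6, because C4 carries none, so the conjugated C6=C5–C4=C15 diene should result, the less strained (5E)-isomer being expected.

**Step 11**
Reactants: 18 diallyl 8-(tert-butyldimethylsilyloxy)-14-(isobutyryloxy)germacra-1(10),4(15),5-triene-12,13-dioate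
Product: 19 8-(tert-butyldimethylsilyloxy)-14-(isobutyryloxy)germacra-1(10),4(15),5-triene-12,13-dioic acid
Conditions: Pd(PPh3)4 (5 mol%), morpholine, THF, 0 °C; aqueous citric acid
Reagents that add atoms: none
Why: Tsuji–Trost deallylation with zerovalent palladium and morpholine as allyl acceptor should cleave the unsubstituted allyl esters much faster than the hindered trisubstituted allylic isobutyrate.

**Step 12**
Reactants: 19 8-(tert-butyldimethylsilyloxy)-14-(isobutyryloxy)germacra-1(10),4(15),5-triene-12,13-dioic acid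
Product: 20 15-acetoxy-8-(tert-butyldimethylsilyloxy)-14-(isobutyryloxy)germacra-1(10),4-dien-6,12-olid-13-oic acid
Conditions: Pd(OAc)2 (10 mol%), 1,4-benzoquinone (2 equiv), LiOAc, AcOH–acetone 1:4, 25 °C
Reagents that add atoms: acetic acid, CC(=O)O
Why: Divalent palladium binds the C6=C5–C4=C15 diene, one carboxyl group of the malonic acid adds to C6 anti to the metal to give a C5–C4–C15 π-allylpalladium intermediate, acetate attacks its primary terminus C15, and benzoquinone reoxidises the zerovalent palladium released. The closest known reaction type is the palladium-catalysed intramolecular 1,4-acyloxylation of conjugated dienes by a tethered carboxylic acid (1,4-acetoxylactonisation of dienylacetic acids). The γ-lactone closes in a 5-exo-trig mode by O–C6 bond formation. C6 is controlled by C7: with H7 eclipsing the C5=C6 bond, C11 lies over one face of C6 and C8 under the other, so oxygen should be delivered from the C11 side and H6 should end trans to H7 (6,7-trans lactone) whichever diastereotopic carboxyl reacts, the C11 centre forming as a mixture that step 13 removes. The step needs 1,4- over 1,2-addition, which the unhindered primary C15 terminus and the oxygen next to the other terminus should secure, and the ring-cis C4=C5 geometry, which the π-allyl should inherit from the s-trans diene (C6 syn to C3) that the ten-membered ring favours. The diene reacts in preference to the isolated C1=C10 olefin because divalent palladium binds 1,3-dienes far more strongly.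

**Step 13**
Reactants: 20 15-acetoxy-8-(tert-butyldimethylsilyloxy)-14-(isobutyryloxy)germacra-1(10),4-dien-6,12-olid-13-oic acid
Product: 22 8-O-(tert-butyldimethylsilyl) ether of the target, via Mannich base 21 (not isolated)
Conditions: Et2NH, 37% aqueous CH2O, rt; then NaOAc, AcOH, 70 °C
Reagents that add atoms: formaldehyde, C=O
Why: Mannich reaction of the malonic half-acid followed by decarboxylative loss of Et2NH should install the exocyclic methylene without touching the acetate or isobutyrate; the C11 stereocentre disappears.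

**Step 14**
Reactants: 22 8-O-(tert-butyldimethylsilyl) ether of the target
Product: 23 target CNP0312458.1
Conditions: HF·pyridine, THF–pyridine, 0 °C to rt
Reagents that add atoms: none
Why: fluoride cleavage of the silyl ether under mildly acidic conditions should avoid translactonisation to O8 and conjugate addition to the methylene lactone.

**Compound list**

1 | pent-4-yn-1-ol | C#CCCCO | starting material
2 | 4-iodopent-4-en-1-ol | C=C(I)CCCO | intermediate
3 | 4-iodopent-4-enal | C=C(I)CCC=O | intermediate
4 | (R)-5-(hydroxymethyl)dihydrofuran-2(3H)-one | O=C1CC[C@@H](O1)CO | starting material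
5 | (R)-5-oxotetrahydrofuran-2-carbaldehyde | O=C1CC[C@@H](O1)C=O | intermediate
6 | (R)-5-vinyldihydrofuran-2(3H)-one | O=C1CC[C@@H](O1)C=C | intermediate
7 | lithium aldolate of 6 and 3 (two new centres, mixture) | O=C1O[C@@H](C=C)CC1C([O-])CCC(I)=C.[Li+] | intermediate
8 | methanesulfonate of the aldol (mixture) | O=C1O[C@@H](C=C)CC1C(OS(C)(=O)=O)CCC(I)=C | intermediate
9 | (R,E)-3-(4-iodopent-4-en-1-ylidene)-5-vinyldihydrofuran-2(3H)-one | O=C1O[C@@H](C=C)C/C1=C\CCC(I)=C | intermediate
10 | (R,E)-2-(2-hydroxybut-3-en-1-yl)-6-iodohepta-2,6-dien-1-ol | OC/C(=C/CCC(I)=C)C[C@@H](O)C=C | intermediate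
11 | (R,E)-2-(2-hydroxybut-3-en-1-yl)-6-iodohepta-2,6-dien-1-yl isobutyrate | CC(C)C(=O)OC/C(=C/CCC(I)=C)C[C@@H](O)C=C | intermediate
12 | (R,E)-2-[2-(tert-butyldimethylsilyloxy)but-3-en-1-yl]-6-iodohepta-2,6-dien-1-yl isobutyrate | CC(C)C(=O)OC/C(=C/CCC(I)=C)C[C@@H](O[Si](C)(C)C(C)(C)C)C=C | intermediate
13 | (E)-but-2-enal | C/C=C/C=O | starting material
14 | (2E,4R,6E)-4-(tert-butyldimethylsilyloxy)-10-iodo-6-(isobutyryloxymethyl)undeca-2,6,10-trienal | CC(C)C(=O)OC/C(=C/CCC(I)=C)C[C@@H](O[Si](C)(C)C(C)(C)C)/C=C/C=O | intermediate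
15 | diallyl malonate | C=CCOC(=O)CC(=O)OCC=C | starting material
16 | diallyl 2-[(3R,4R,6E)-4-(tert-butyldimethylsilyloxy)-10-iodo-6-(isobutyryloxymethyl)-1-oxoundeca-6,10-dien-3-yl]malonate | C=CCOC(=O)C(C(=O)OCC=C)[C@@H](CC=O)[C@H](O[Si](C)(C)C(C)(C)C)C/C(COC(=O)C(C)C)=C\CCC(I)=C | intermediate
17 | diallyl 8-(tert-butyldimethylsilyloxy)-5-hydroxy-14-(isobutyryloxy)germacra-1(10),4(15)-diene-12,13-dioate (C5 epimers; C2 cis to C9; C7 and C8 as in the target) | C=CCOC(=O)C(C(=O)OCC=C)[C@H]1CC(O)C(=C)CC/C=C(/COC(=O)C(C)C)C[C@H]1O[Si](C)(C)C(C)(C)C | intermediate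
18 | diallyl 8-(tert-butyldimethylsilyloxy)-14-(isobutyryloxy)germacra-1(10),4(15),5-triene-12,13-dioate (5E; rest as 17) | C=CCOC(=O)C(C(=O)OCC=C)[C@H]1/C=C/C(=C)CC/C=C(/COC(=O)C(C)C)C[C@H]1O[Si](C)(C)C(C)(C)C | intermediate
19 | 8-(tert-butyldimethylsilyloxy)-14-(isobutyryloxy)germacra-1(10),4(15),5-triene-12,13-dioic acid (stereochemistry as 18) | OC(=O)C(C(=O)O)[C@H]1/C=C/C(=C)CC/C=C(/COC(=O)C(C)C)C[C@H]1O[Si](C)(C)C(C)(C)C | intermediate
20 | 15-acetoxy-8-(tert-butyldimethylsilyloxy)-14-(isobutyryloxy)germacra-1(10),4-dien-6,12-olid-13-oic acid (C6, C7, C8 as in the target; C11 epimers) | OC(=O)C1C(=O)O[C@@H]2/C=C(/COC(C)=O)CC/C=C(/COC(=O)C(C)C)C[C@@H](O[Si](C)(C)C(C)(C)C)[C@@H]12 | intermediate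
21 | 11-(diethylaminomethyl) derivative of 20 (Mannich base) | CCN(CC)CC1(C(O)=O)C(=O)O[C@@H]2/C=C(/COC(C)=O)CC/C=C(/COC(=O)C(C)C)C[C@@H](O[Si](C)(C)C(C)(C)C)[C@@H]12 | intermediate
22 | 8-O-(tert-butyldimethylsilyl) ether of the target | C=C1C(=O)O[C@@H]2/C=C(/COC(C)=O)CC/C=C(/COC(=O)C(C)C)C[C@@H](O[Si](C)(C)C(C)(C)C)[C@@H]12 | intermediate
23 | CNP0312458.1, (6R,7R,8R), 6,7-trans lactone, both ring olefins ring-cis | C=C1C(=O)O[C@@H]2/C=C(/COC(C)=O)CC/C=C(/COC(=O)C(C)C)C[C@@H](O)[C@@H]12 | target

**Step count and risks**

Total: 14 steps. Longest linear sequence: 13 steps (from 1 to 23: steps 1, 2 and 4 to 14); the branch from 4 (step 3) joins at step 4.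

Step 12. What may go wrong: oxygen is delivered to the wrong face of C6 (6,7-cis lactone), or acetate enters at C5 instead of C15. The fallback sets out from 19 and comes back at 20. Iodolactonisation under equilibrating conditions (I2, MeCN, 0 °C, no base) should give the thermodynamically favoured 6,7-trans 5-iodo-6,12-olide acid F1. AgOAc in AcOH should then ionise the allylic iodide, with acetate entering at the primary C15 and the double bond moving to C4=C5, to give 20.

Step 9. What may go wrong: oligomerisation competes with closure of the medium ring, or the new C5 alkoxide lactonises onto a malonate ester. The fallback sets out from 14 and comes back at 20; it closes the same C4–C5 bond at the sp2–sp2 level and makes step 10 unnecessary. Step 8 run with dimethyl malonate gives the dimethyl ester aldehyde F2. KN(SiMe3)2 (2.2 equiv, the first equivalent masking the malonate as its enolate) and PhNTf2 at −78 °C give the (Z)-enol triflate F3. Stille–Kelly ring closure (Me3SnSnMe3, Pd(PPh3)4, LiCl, dioxane, 90 °C, high dilution) should give the (5Z)-diene dimethyl ester F4. Me3SnOH in ClCH2CH2Cl at 70 °C should give the (5Z)-diacid F5. Under the step 12 conditions F5 should converge on 20, since C6 becomes sp3 and the s-trans diene conformer again places C6 syn to C3.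

Step 10. What may go wrong: allylic transposition of the sulfamate (nitrogen attack at C15) instead of elimination. The fallback sets out from 17 and comes back at 18. Mitsunobu substitution (PhSH, PPh3, DIAD) gives the allylic phenyl sulfide F6. Oxidation with one equivalent of mCPBA at −78 °C gives the sulfoxide F7. Thermal syn-elimination in toluene at 90 °C can again only take a hydrogen from C6 and should give 18; the reversible sulfoxide–sulfenate shift returns the same sulfoxide, while the elimination is irreversible.

**Further compounds**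

F1 | step 12 | 5-iodo-8-(tert-butyldimethylsilyloxy)-14-(isobutyryloxy)germacra-1(10),4(15)-dien-6,12-olid-13-oic acid | OC(=O)C1C(=O)O[C@@H]2C(I)C(=C)CC/C=C(/COC(=O)C(C)C)C[C@@H](O[Si](C)(C)C(C)(C)C)[C@@H]12
F2 | step 9 | dimethyl 2-[(3R,4R,6E)-4-(tert-butyldimethylsilyloxy)-10-iodo-6-(isobutyryloxymethyl)-1-oxoundeca-6,10-dien-3-yl]malonate | COC(=O)C(C(=O)OC)[C@@H](CC=O)[C@H](O[Si](C)(C)C(C)(C)C)C/C(COC(=O)C(C)C)=C\CCC(I)=C
F3 | step 9 | (Z)-enol triflate of F2 | COC(=O)C(C(=O)OC)[C@@H](/C=C\OS(=O)(=O)C(F)(F)F)[C@H](O[Si](C)(C)C(C)(C)C)C/C(COC(=O)C(C)C)=C\CCC(I)=C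
F4 | step 9 | dimethyl 8-(tert-butyldimethylsilyloxy)-14-(isobutyryloxy)germacra-1(10),4(15),5-triene-12,13-dioate, 5Z | COC(=O)C(C(=O)OC)[C@H]1/C=C\C(=C)CC/C=C(/COC(=O)C(C)C)C[C@H]1O[Si](C)(C)C(C)(C)C
F5 | step 9 | 5Z isomer of 19 | OC(=O)C(C(=O)O)[C@H]1/C=C\C(=C)CC/C=C(/COC(=O)C(C)C)C[C@H]1O[Si](C)(C)C(C)(C)C
F6 | step 10 | 5-phenylthio analogue of 17 | C=CCOC(=O)C(C(=O)OCC=C)[C@H]1CC(Sc2ccccc2)C(=C)CC/C=C(/COC(=O)C(C)C)C[C@H]1O[Si](C)(C)C(C)(C)C
F7 | step 10 | 5-phenylsulfinyl analogue of 17 | C=CCOC(=O)C(C(=O)OCC=C)[C@H]1CC(S(=O)c2ccccc2)C(=C)CC/C=C(/COC(=O)C(C)C)C[C@H]1O[Si](C)(C)C(C)(C)C
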